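Start with the nucleophile.

| flask | electrophile | nucleophile | remark | time |
|---|---|---|---|---|
| Wednesday's | 0.13 M | 1.1 equiv | run made earlier |  |
| east | 0.20 M | 1.10 equiv |  | 3.0 h |
| north-west | 0.20 M | 1.40 equiv |  | 3.0 h |
| south-east | 0.20 M | 1.90 equiv |  | 3.0 h |

Wednesday's run (percent of the electrophile charged)

| time / min | electrophile / % | target / % |
|---|---|---|
| 6.00 | 85.4 | 13.3 |
| 15.0 | 70.5 | 20.0 |
| 30.0 | 54.5 | 22.7 |
| 50.0 | 43.2 | 19.6 |
| 60.0 | 41.0 | 17.5 |

(scatter of a reading: 0.5 percentage points)

- what was read earlier has a scatter of 0.5 percentage points, one standard deviation

- part of the electrophile that has reacted at the end, east
- part of the electrophile that has reacted at the end, north-west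
- part of the electrophile that has reacted at the end, south-east
- what raising the equivalents of nucleophile from its lowest to its highest value here does to the part of the electrophile that has reacted (changes below 5 percentage points count as none) (it rises / no change / it falls)

Why does Wednesday's electrophile slow down? Per electrophile present, its loss reads 0.0263 min⁻¹ up to 6.00 min, but 0.00523 min⁻¹ between 50.0 min and 60.0 min, a fall by a factor of 5.03.

Is that the nucleophile being used one for one? No: 1.1 equiv was charged and 59.0 % of the electrophile had reacted, so one for one would leave nucleophile standing.

What, then, does a pass cost? Dividing the charge by what reacted gives 1.86 equiv. I call this the toll, the equivalents of nucleophile spent for each electrophile that passes through the nucleophile step.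

Where is that weak? Target falls from 22.7 % to 17.5 % while electrophile still drops, so some electrophile may be leaving by another way without paying, which would raise the toll. Nucleophile still unspent at the last reading would lower it. The two pull against each other, so I keep the toll as read, 1.86 equiv.

What does it give here? The reach, charge over toll, is the part of the electrophile the nucleophile can pass: 59.0 % in east, 75.1 % in north-west, 102 % in south-east.

And the commitment? In east the reach stays below the charge, which makes the nucleophile the limiting reagent despite its 1.10 equiv, so my reckoning has east stop short of full reaction. South-east's reach covers its charge, and the part reacted rises, with the reach growing by 43 percentage points, above the margin.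

The forecast gave 87 %, 93 % and 98 % for east, north-west and south-east, in east higher than my reach, with the trend "it rises", on the ground that “the side reaction keeps eating electrophile after the nucleophile is gone”.

The flasks give 79.7 %, 91.6 % and 99.1 %; it rises, by 19 points.

    electrophile + target → side product B (k = 0.160 M⁻¹ min⁻¹)
    nucleophile + acid set free ⇌ protonated nucleophile, settled at all times (K = 30000 M⁻¹)
    target → over-reaction product (k = 0.0140 min⁻¹)
    electrophile + nucleophile → acid set free + target (k = 0.200 M⁻¹ min⁻¹)
    acid set free + target → side product A (k = 0.230 M⁻¹ min⁻¹)

Counting passes by protonated nucleophile, acid set free and side product A together, east paid 1.99 equiv per pass, against the toll of 1.86 equiv, and its 79.7 % stands above its reach of 59.0 %. At 3.00 h in east, with 1.21 % of the nucleophile left, the nucleophile step used electrophile slower than the path from electrophile + target to side product B did, at 0.79 of that rate. The neighbour with 0.34 M of electrophile, at the same 1.10 equiv, paid 1.98 equiv per pass and reached 85.6 %.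

The readings were computed with constants of no real substance, and the scatter is random.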